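**Retrosynthetic overview**
1. Carotenoid numbering is used: unprimed is the acetylenic half (ring A), primed is the epoxy-ketone half (ring B). The last disconnection is the C12–C13 sp2–sp2 single bond. It gives the C16 dienynyl stannane 13 (C12–Sn) and the C24 pentaenone iodide 34 (C13–I), which are joined unprotected by a Stille coupling.
2. Enabling feature: the C13(Me)=C14–C15=C15'–C14'=C13'(Me) octatriene core is locally C2-symmetric. Each end is a methyl-bearing, fully substituted alkene carbon joined to a CH=CH unit (C12, C12'). One symmetric diiodide 23 therefore serves both wings, and its C–I carbons hold the (E) geometry.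
3. 34 comes from 23 and the C16 stannyl dienone 33 (C12'–C13' bond). 33 comes from the β,γ-epoxy aldehyde 31 and the iodo-stannyl diene 19 (C8'–C9' bond by Nozaki–Hiyama–Kishi reaction, then MnO2).
4. Both wings come from one enol triflate 4, made from actinol 1. Sonogashira coupling at C6–C7 leads to 13. Carbonylation, Sharpless epoxidation and one-carbon homologation lead to 31. All three C(Me)=CH units (C9', C13', C13) come from iodide 17.
5. Ring order: rings A and B are carried in from 1. The only ring made is the C5'–C6' oxirane on ring B (step 16). The key step closes no ring.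

Key step: step 24

Assumption: actinol 1 is taken as purchasable (it is the industrial zeaxanthin building block), and the C8' carbinol of 32 is carried as an epimer mixture because step 22 erases this centre. All polyene steps are run in the dark under argon.

**Route**

Step 1
Reactants: 1 (4R,6R)-4-hydroxy-2,2,6-trimethylcyclohexan-1-one (actinol)
Product: 2 (4R,6R)-4-(tert-butyldimethylsilyloxy)-2,2,6-trimethylcyclohexan-1-one
Conditions: TBSCl, imidazole, DMF, rt
Reagents that add atoms: tert-butyldimethylsilyl chloride, CC(C)(C)[Si](C)(C)Cl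
Why: Imidazole-promoted silyl ether formation masks the only hydroxyl against the strong base of step 2 and touches no stereocentre.

Step 2
Reactants: 2 silyl ether of actinol
Product: 4 (R)-4-(tert-butyldimethylsilyloxy)-2,6,6-trimethylcyclohex-1-en-1-yl trifluoromethanesulfonate, via lithium enolate 3 (not isolated)
Conditions: LiN(i-Pr)2, THF, −78 °C; then PhNTf2, −78 °C → rt
Reagents that add atoms: N-phenylbis(trifluoromethanesulfonimide), O=S(=O)(N(c1ccccc1)S(=O)(=O)C(F)(F)F)C(F)(F)F
Why: Enol triflate formation works because only one α-carbon bears hydrogen (the other is quaternary), so O-sulfonylation of the single possible enolate gives the tetrasubstituted C5=C6 triflate, erasing the unneeded methyl-bearing centre and keeping the carbinol centre.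

Step 3
Reactants: 4 enol triflate; 5 (E)-3-methylpent-2-en-4-yn-1-ol
Product: 6 (E)-5-[(R)-4-(tert-butyldimethylsilyloxy)-2,6,6-trimethylcyclohex-1-en-1-yl]-3-methylpent-2-en-4-yn-1-ol
Conditions: Pd(PPh3)4 (cat.), CuI (cat.), i-Pr2NH, DMF, 50 °C
Reagents that add atoms: none
Why: Sonogashira coupling of an alkenyl triflate and a terminal alkyne forms C6–C7, and the (E)-C9=C10 geometry is carried in unchanged from 5.

Step 4
Reactants: 6 silyl-protected C15 enynol
Product: 7 (E)-5-[(R)-4-hydroxy-2,6,6-trimethylcyclohex-1-en-1-yl]-3-methylpent-2-en-4-yn-1-ol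
Conditions: n-Bu4NF, THF, rt
Reagents that add atoms: none
Why: Fluoride-induced silyl ether cleavage is placed here, where nothing is sensitive to base or fluoride, so that the end game needs no deprotection.

Step 5
Reactants: 7 C15 diol
Product: 8 (E)-5-[(R)-4-hydroxy-2,6,6-trimethylcyclohex-1-en-1-yl]-3-methylpent-2-en-4-ynal
Conditions: activated MnO2, CH2Cl2, rt
Reagents that add atoms: none
Why: Chemoselective allylic oxidation by MnO2 converts only the primary allylic alcohol and leaves the unactivated secondary C3 hydroxyl alone.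

Step 6
Reactants: 9 diiodomethane; 10 tributyltin chloride
Product: 12 tributyl(diiodomethyl)stannane, via diiodomethyllithium 11 (not isolated)
Conditions: LiN(i-Pr)2, THF, −78 °C; then n-Bu3SnCl, −78 °C → rt, dark
Reagents that add atoms: none
Why: Deprotonation of diiodomethane followed by substitution at tin by the carbenoid gives the gem-diiodide needed for chromium olefination.

Step 7
Reactants: 8 C15 enynal; 12 tributyl(diiodomethyl)stannane
Product: 13 (R)-3,5,5-trimethyl-4-[(3E,5E)-3-methyl-6-(tributylstannyl)hexa-3,5-dien-1-yn-1-yl]cyclohex-3-en-1-ol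
Conditions: CrCl2 (excess), DMF/THF, rt, dark
Reagents that add atoms: none
Why: In the Takai–Hodgson olefination the gem-dichromium species from 12 adds to the aldehyde and eliminates to the (E)-C11=C12 alkenylstannane, and this weakly basic reagent tolerates the free hydroxyl and the alkyne.

Step 8
Reactants: 14 but-2-yn-1-ol
Product: 17 (E)-3-iodobut-2-en-1-ol, via aluminium alkoxide 15 (not isolated), via alkenylzirconocene 16 (not isolated)
Conditions: i-Bu2AlH (1 equiv), THF, 0 °C; then Cp2ZrCl2/i-Bu2AlH (gives Cp2Zr(H)Cl), 0 °C → rt; then I2, −78 °C; aq. work-up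
Reagents that add atoms: iodine, [I][I]
Why: In this hydrozirconation–iodination, syn addition of Cp2Zr(H)Cl to the alkoxide-masked alkyne places zirconium on the methyl-bearing carbon remote from oxygen, and iodinolysis with retention gives the (E)-2-iodoalkene unit.

Step 9
Reactants: 17 (E)-3-iodobut-2-en-1-ol
Product: 18 (E)-3-iodobut-2-enal
Conditions: activated MnO2, CH2Cl2, rt, dark; used promptly
Reagents that add atoms: none
Why: Neutral allylic oxidation by MnO2 gives the β-iodo enal without loss of iodide or of alkene geometry.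

Step 10
Reactants: 18 (E)-3-iodobut-2-enal; 12 tributyl(diiodomethyl)stannane
Product: 19 tributyl[(1E,3E)-4-iodopenta-1,3-dien-1-yl]stannane
Conditions: CrCl2 (excess, nickel-free), DMF/THF, rt, dark
Reagents that add atoms: none
Why: Takai–Hodgson olefination builds the (E)-C11'=C12' stannane, and the hindered 2-iodoalkene is not activated by divalent chromium when no nickel salt is present.

Step 11
Reactants: 17 (E)-3-iodobut-2-en-1-ol
Product: 20 (E)-1-bromo-3-iodobut-2-ene
Conditions: CBr4, PPh3, CH2Cl2, 0 °C
Reagents that add atoms: tetrabromomethane, BrC(Br)(Br)Br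
Why: The Appel reaction replaces the primary allylic hydroxyl by bromide under neutral conditions without allylic transposition or change at the alkenyl iodide.

Step 12
Reactants: 20 allylic bromide
Product: 21 diethyl [(E)-3-iodobut-2-en-1-yl]phosphonate
Conditions: P(OEt)3, neat, 100 °C
Reagents that add atoms: triethyl phosphite, CCOP(OCC)OCC
Why: The Michaelis–Arbuzov reaction takes place only at the sp3 allylic bromide, since the alkenyl iodide is inert to phosphite.

Step 13
Reactants: 21 phosphonate; 18 (E)-3-iodobut-2-enal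
Product: 23 (2E,4E,6E)-2,7-diiodoocta-2,4,6-triene, via sodium phosphonate carbanion 22 (not isolated)
Conditions: NaN(SiMe3)2, THF, −78 °C; then 18, −78 → 0 °C, dark
Reagents that add atoms: none
Why: Horner–Wadsworth–Emmons olefination of an allylic phosphonate and an enal forms the central C15=C15' bond (E)-selectively, and the non-nucleophilic amide base avoids halogen–metal exchange.

Step 14
Reactants: 4 enol triflate
Product: 24 methyl (R)-4-(tert-butyldimethylsilyloxy)-2,6,6-trimethylcyclohex-1-ene-1-carboxylate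
Conditions: Pd(OAc)2 (cat.), PPh3, CO (1 atm), Et3N, MeOH/DMF, 50 °C
Reagents that add atoms: carbon monoxide, [C-]#[O+]; methanol, CO
Why: Palladium-catalysed alkoxycarbonylation of the alkenyl triflate (oxidative addition, CO insertion, methanolysis) installs C7' on C6' of ring B.

Step 15
Reactants: 24 methyl ester
Product: 25 [(R)-4-(tert-butyldimethylsilyloxy)-2,6,6-trimethylcyclohex-1-en-1-yl]methanol
Conditions: i-Bu2AlH, CH2Cl2, −78 °C; aq. work-up
Reagents that add atoms: none
Why: Hydride reduction of the conjugated ester gives the primary allylic alcohol that serves as the handle for directed epoxidation, and the silyl ether is inert.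

Step 16
Reactants: 25 allylic alcohol
Product: 26 [(1R,4S,6R)-4-(tert-butyldimethylsilyloxy)-2,2,6-trimethyl-7-oxabicyclo[4.1.0]heptan-1-yl]methanol (oxirane anti to the silyloxy group)
Conditions: Ti(Oi-Pr)4 (cat.), D-(−)-diethyl tartrate (cat.), t-BuOOH, 4 Å molecular sieves, CH2Cl2, −20 °C
Reagents that add atoms: tert-butyl hydroperoxide, CC(C)(C)OO
Why: In the Sharpless asymmetric epoxidation the C7' hydroxyl binds the titanium tartrate peroxo complex and the D-(−)-tartrate directs oxygen to the C5'=C6' face anti to the C3' silyloxy group, so C5' and C6' are set together by reagent control in one syn addition.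

Step 17
Reactants: 26 epoxy alcohol
Product: 27 (1S,4S,6R)-4-(tert-butyldimethylsilyloxy)-2,2,6-trimethyl-7-oxabicyclo[4.1.0]heptane-1-carbaldehyde
Conditions: (n-Pr4N)RuO4 (cat.), N-methylmorpholine N-oxide, 4 Å molecular sieves, CH2Cl2, rt
Reagents that add atoms: none
Why: The Ley–Griffith oxidation is neutral and non-aqueous, stops at the non-enolisable epoxy aldehyde and leaves the oxirane and silyl ether intact.

Step 18
Reactants: 27 epoxy aldehyde
Product: 28 tert-butyl{[(1R,4S,6R)-1-ethynyl-2,2,6-trimethyl-7-oxabicyclo[4.1.0]heptan-4-yl]oxy}dimethylsilane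
Conditions: dimethyl (1-diazo-2-oxopropyl)phosphonate, K2CO3, MeOH, 0 °C → rt
Reagents that add atoms: dimethyl (1-diazo-2-oxopropyl)phosphonate, CC(=O)C(=[N+]=[N-])P(=O)(OC)OC
Why: Ohira–Bestmann homologation turns the non-enolisable aldehyde into the terminal alkyne and adds C8' without touching the adjacent quaternary C6'.

Step 19
Reactants: 28 silyl-protected epoxy alkyne
Product: 29 (1R,4S,6R)-1-ethynyl-2,2,6-trimethyl-7-oxabicyclo[4.1.0]heptan-4-ol
Conditions: n-Bu4NF, THF, rt
Reagents that add atoms: none
Why: Fluoride-induced silyl ether cleavage is done at this robust stage, before any base-labile β,γ-epoxy carbonyl group or acid-labile stannane exists.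

Step 20
Reactants: 29 epoxy alkynol
Product: 31 2-[(1S,4S,6R)-4-hydroxy-2,2,6-trimethyl-7-oxabicyclo[4.1.0]heptan-1-yl]acetaldehyde, via alkenylborane 30 (not isolated)
Conditions: (c-C6H11)2BH (2.2 equiv), THF, 0 °C; then 30% H2O2, pH 7 phosphate buffer, 0 °C; used without storage
Reagents that add atoms: hydrogen peroxide, OO
Why: In this anti-Markovnikov alkyne hydroboration–oxidation the bulky dialkylborane adds once and syn, placing boron on terminal C8' (a second equivalent only borylates the hydroxyl), and buffered peroxide gives the enol and hence the aldehyde at a pH where the C7' protons stay in place.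

Step 21
Reactants: 31 β,γ-epoxy aldehyde; 19 iodo-stannyl diene
Product: 32 (3E,5E)-1-[(1S,4S,6R)-4-hydroxy-2,2,6-trimethyl-7-oxabicyclo[4.1.0]heptan-1-yl]-3-methyl-6-(tributylstannyl)hexa-3,5-dien-2-ol (both C8' epimers)
Conditions: CrCl2 (excess), NiCl2 (cat.), DMF, rt, dark
Reagents that add atoms: none
Why: In the Nozaki–Hiyama–Kishi reaction the non-basic alkenylchromium reagent formed at the C9'–I bond with retention adds to the enolisable aldehyde without deprotonating C7', and the new C8' centre is left uncontrolled because step 22 removes it.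

Step 22
Reactants: 32 stannyl dienol
Product: 33 (3E,5E)-1-[(1S,4S,6R)-4-hydroxy-2,2,6-trimethyl-7-oxabicyclo[4.1.0]heptan-1-yl]-3-methyl-6-(tributylstannyl)hexa-3,5-dien-2-one
Conditions: activated neutral MnO2, CH2Cl2, rt, dark
Reagents that add atoms: none
Why: Chemoselective allylic oxidation by MnO2 converts only the dienylic C8' alcohol into the ketone, leaves the unactivated C3' hydroxyl alone and brings in no base that could open the oxirane.

Step 23
Reactants: 33 C16 stannyl dienone; 23 diiodotriene (3 equiv)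
Product: 34 (3E,5E,7E,9E,11E)-1-[(1S,4S,6R)-4-hydroxy-2,2,6-trimethyl-7-oxabicyclo[4.1.0]heptan-1-yl]-12-iodo-3,7-dimethyltrideca-3,5,7,9,11-pentaen-2-one
Conditions: Pd2(dba)3·CHCl3 (cat.), AsPh3, N-methylpyrrolidinone, rt, slow addition of 33, dark
Reagents that add atoms: none
Why: This stereoretentive Stille coupling forms C12'–C13', and because both ends of 23 are equivalent no regiochemical question arises, while excess 23 and slow addition of 33 favour single coupling.

Step 24
Reactants: 34 C24 pentaenone iodide; 13 C16 dienynyl stannane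
Product: 35 target, (3R)-ring A, (3'S,5'R,6'S)-ring B, all-E
Conditions: Pd2(dba)3·CHCl3 (cat.), AsPh3, N-methylpyrrolidinone, rt → 40 °C, argon, dark
Reagents that add atoms: none
Why: Zerovalent palladium inserts into the C13–I bond of 34 with retention, the AsPh3-ligated alkenylpalladium iodide accepts the C12 dienyl group from tin of 13 in the rate-limiting transmetalation, and reductive elimination forms C12–C13 with both alkene geometries kept. The closest known reaction type is the Stille alkenyl iodide–alkenylstannane coupling as used for retinoid and carotenoid polyenes, including couplings at methyl-bearing alkene carbons. It closes no ring and creates no stereocentre; C3, C3', C5' and C6' are remote spectators, and the stereochemical task, (E) at C11=C12 and C13=C14, is met by the stereoretentive mechanism acting on geometries fixed in steps 7 and 8. It needs chemoselectivity for one C–I and one C–Sn bond beside two free hydroxyls, the C7≡C8 alkyne, the C8' ketone and the C5'–C6' oxirane, and this is secured because each half carries exactly one reactive terminus, tin sits on an unhindered CH so that the hindrance of fully substituted C13 falls on the fast oxidative addition, and the oxirane is insulated from the polyene by C7'H2 and cannot ionise to an allylpalladium species. The medium is neutral and free of base and fluoride, so the acidic C7' methylene cannot trigger β-opening of the oxirane. In one operation C16 and C24 are united, the ene-yne-heptaenone chromophore is completed and the unprotected target is released.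

**Compound list**
1 | (4R,6R)-4-hydroxy-2,2,6-trimethylcyclohexan-1-one (actinol, OH and C6 methyl trans) | C[C@H]1C(=O)C(C)(C)C[C@H](O)C1 | starting material
2 | (4R,6R)-4-(tert-butyldimethylsilyloxy)-2,2,6-trimethylcyclohexan-1-one | C[C@H]1C(=O)C(C)(C)C[C@H](O[Si](C)(C)C(C)(C)C)C1 | intermediate
3 | lithium (R)-4-(tert-butyldimethylsilyloxy)-2,6,6-trimethylcyclohex-1-en-1-olate | CC1=C(O[Li])C(C)(C)C[C@H](O[Si](C)(C)C(C)(C)C)C1 | intermediate
4 | (R)-4-(tert-butyldimethylsilyloxy)-2,6,6-trimethylcyclohex-1-en-1-yl trifluoromethanesulfonate | CC1=C(OS(=O)(=O)C(F)(F)F)C(C)(C)C[C@H](O[Si](C)(C)C(C)(C)C)C1 | intermediate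
5 | (E)-3-methylpent-2-en-4-yn-1-ol | C#C/C(C)=C/CO | starting material
6 | (E)-5-[(R)-4-(tert-butyldimethylsilyloxy)-2,6,6-trimethylcyclohex-1-en-1-yl]-3-methylpent-2-en-4-yn-1-ol | CC1=C(C#C/C(C)=C/CO)C(C)(C)C[C@H](O[Si](C)(C)C(C)(C)C)C1 | intermediate
7 | (E)-5-[(R)-4-hydroxy-2,6,6-trimethylcyclohex-1-en-1-yl]-3-methylpent-2-en-4-yn-1-ol | CC1=C(C#C/C(C)=C/CO)C(C)(C)C[C@H](O)C1 | intermediate
8 | (E)-5-[(R)-4-hydroxy-2,6,6-trimethylcyclohex-1-en-1-yl]-3-methylpent-2-en-4-ynal | CC1=C(C#C/C(C)=C/C=O)C(C)(C)C[C@H](O)C1 | intermediate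
9 | diiodomethane | C(I)I | starting material
10 | tributyltin chloride | CCCC[Sn](Cl)(CCCC)CCCC | starting material
11 | diiodomethyllithium | [Li]C(I)I | intermediate
12 | tributyl(diiodomethyl)stannane | CCCC[Sn](CCCC)(CCCC)C(I)I | intermediate
13 | (R)-3,5,5-trimethyl-4-[(3E,5E)-3-methyl-6-(tributylstannyl)hexa-3,5-dien-1-yn-1-yl]cyclohex-3-en-1-ol | CC1=C(C#C/C(C)=C/C=C/[Sn](CCCC)(CCCC)CCCC)C(C)(C)C[C@H](O)C1 | intermediate
14 | but-2-yn-1-ol | CC#CCO | starting material
15 | diisobutylaluminium but-2-yn-1-olate | CC#CCO[Al](CC(C)C)CC(C)C | intermediate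
16 | chlorobis(cyclopentadienyl)zirconium (E)-alkenyl derived from 15 (Zr on the methyl-bearing carbon, trans to CH2O) | C/C(=C\CO[Al](CC(C)C)CC(C)C)[Zr+2]Cl.c1cc[cH-]c1.c1cc[cH-]c1 | intermediate
17 | (E)-3-iodobut-2-en-1-ol | I/C(C)=C/CO | intermediate
18 | (E)-3-iodobut-2-enal | I/C(C)=C/C=O | intermediate
19 | tributyl[(1E,3E)-4-iodopenta-1,3-dien-1-yl]stannane | I/C(C)=C/C=C/[Sn](CCCC)(CCCC)CCCC | intermediate
20 | (E)-1-bromo-3-iodobut-2-ene | I/C(C)=C/CBr | intermediate
21 | diethyl [(E)-3-iodobut-2-en-1-yl]phosphonate | I/C(C)=C/CP(=O)(OCC)OCC | intermediate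
22 | sodium salt of the α-carbanion of 21 | I/C(C)=C/[CH-]P(=O)(OCC)OCC.[Na+] | intermediate
23 | (2E,4E,6E)-2,7-diiodoocta-2,4,6-triene | I/C(C)=C/C=C/C=C(C)/I | intermediate
24 | methyl (R)-4-(tert-butyldimethylsilyloxy)-2,6,6-trimethylcyclohex-1-ene-1-carboxylate | COC(=O)C1=C(C)C[C@@H](O[Si](C)(C)C(C)(C)C)CC1(C)C | intermediate
25 | [(R)-4-(tert-butyldimethylsilyloxy)-2,6,6-trimethylcyclohex-1-en-1-yl]methanol | OCC1=C(C)C[C@@H](O[Si](C)(C)C(C)(C)C)CC1(C)C | intermediate
26 | [(1R,4S,6R)-4-(tert-butyldimethylsilyloxy)-2,2,6-trimethyl-7-oxabicyclo[4.1.0]heptan-1-yl]methanol | OC[C@@]12O[C@]1(C)C[C@@H](O[Si](C)(C)C(C)(C)C)CC2(C)C | intermediate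
27 | (1S,4S,6R)-4-(tert-butyldimethylsilyloxy)-2,2,6-trimethyl-7-oxabicyclo[4.1.0]heptane-1-carbaldehyde | O=C[C@@]12O[C@]1(C)C[C@@H](O[Si](C)(C)C(C)(C)C)CC2(C)C | intermediate
28 | tert-butyl{[(1R,4S,6R)-1-ethynyl-2,2,6-trimethyl-7-oxabicyclo[4.1.0]heptan-4-yl]oxy}dimethylsilane | C#C[C@@]12O[C@]1(C)C[C@@H](O[Si](C)(C)C(C)(C)C)CC2(C)C | intermediate
29 | (1R,4S,6R)-1-ethynyl-2,2,6-trimethyl-7-oxabicyclo[4.1.0]heptan-4-ol | C#C[C@@]12O[C@]1(C)C[C@@H](O)CC2(C)C | intermediate
30 | (E)-alkenyl(dicyclohexyl)borane from 29, C3' oxygen as dicyclohexylborinate | C1CCCCC1B(C1CCCCC1)/C=C/[C@@]12O[C@]1(C)C[C@@H](OB(C3CCCCC3)C3CCCCC3)CC2(C)C | intermediate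
31 | 2-[(1S,4S,6R)-4-hydroxy-2,2,6-trimethyl-7-oxabicyclo[4.1.0]heptan-1-yl]acetaldehyde | O=CC[C@@]12O[C@]1(C)C[C@@H](O)CC2(C)C | intermediate
32 | (3E,5E)-1-[(1S,4S,6R)-4-hydroxy-2,2,6-trimethyl-7-oxabicyclo[4.1.0]heptan-1-yl]-3-methyl-6-(tributylstannyl)hexa-3,5-dien-2-ol (carbinol epimers) | CCCC[Sn](CCCC)(CCCC)/C=C/C=C(\C)C(O)C[C@@]12O[C@]1(C)C[C@@H](O)CC2(C)C | intermediate
33 | (3E,5E)-1-[(1S,4S,6R)-4-hydroxy-2,2,6-trimethyl-7-oxabicyclo[4.1.0]heptan-1-yl]-3-methyl-6-(tributylstannyl)hexa-3,5-dien-2-one | CCCC[Sn](CCCC)(CCCC)/C=C/C=C(\C)C(=O)C[C@@]12O[C@]1(C)C[C@@H](O)CC2(C)C | intermediate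
34 | (3E,5E,7E,9E,11E)-1-[(1S,4S,6R)-4-hydroxy-2,2,6-trimethyl-7-oxabicyclo[4.1.0]heptan-1-yl]-12-iodo-3,7-dimethyltrideca-3,5,7,9,11-pentaen-2-one | I/C(C)=C/C=C/C=C(C)/C=C/C=C(\C)C(=O)C[C@@]12O[C@]1(C)C[C@@H](O)CC2(C)C | intermediate
35 | all-E (3S,5R,6S,3'R)-5,6-epoxy-3,3'-dihydroxy-7',8'-didehydro-5,6,7,8-tetrahydro-β,β-caroten-8-one | CC1=C(C#C/C(C)=C/C=C/C(C)=C/C=C/C=C(C)/C=C/C=C(\C)C(=O)C[C@@]23O[C@]2(C)C[C@@H](O)CC3(C)C)C(C)(C)C[C@H](O)C1 | target

**Count**
Total steps: 24. Longest linear sequence: 13 (steps 1, 2, 14–24).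

**Steps most likely to fail**

Step 20. During the oxidative work-up the β,γ-epoxy aldehyde may enolise at C7' and open the oxirane to the conjugated γ-hydroxy enal. The borane may also attack the oxirane.
The fallback sets out from 27 and comes back at 31. It makes the aldehyde by a neutral alcohol oxidation instead of from a vinylboron species.
- Wittig methylenation of 27 (Ph3P=CH2, THF) would give the silyl-protected vinyl oxirane F1.
- Hydroboration with 9-borabicyclo[3.3.1]nonane and alkaline peroxide, which is harmless at the alcohol level, would give the silyl-protected 3,4-epoxy alcohol F2.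
- n-Bu4NF would give the epoxy diol F3.
- Catalytic TEMPO and PhI(OAc)2 in CH2Cl2 would oxidise only the primary alcohol to 31, immediately before step 21.

Step 21. Nickel-mediated self-coupling of the iodo-stannane, or loss of tin, may outrun addition to the aldehyde.
The fallback sets out from 31 and 17 and comes back at 32. It installs tin only after the C8'–C9' bond exists.
- The same chromium/nickel addition of tin-free 17 to 31 would give the triol F4.
- TEMPO and PhI(OAc)2 would oxidise only the primary allylic alcohol, giving the hydroxy enal F5.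
- Takai–Hodgson olefination of F5 by 12 would give 32.

Step 24. Slow transmetalation may let three processes compete: homocoupling or protodestannylation of 13, E/Z scrambling, and decay of the long polyenyl iodide that carries the epoxy ketone.
The fallback sets out from 13 and 23 and comes back at 35. It uses the symmetry of the linchpin to invert the order of the two unions.
- 13 would be coupled first with excess 23, forming the same C12–C13 bond on the small linchpin, to give the sturdier ring A pentaenynyl iodide F6.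
- The fragile epoxy ketone would enter only in the last operation, as stannane 33, by Stille coupling at C12'–C13' of F6.

**Further compounds**
F1 | step 20 | tert-butyl{[(1S,4S,6R)-1-ethenyl-2,2,6-trimethyl-7-oxabicyclo[4.1.0]heptan-4-yl]oxy}dimethylsilane | C=C[C@@]12O[C@]1(C)C[C@@H](O[Si](C)(C)C(C)(C)C)CC2(C)C
F2 | step 20 | 2-[(1S,4S,6R)-4-(tert-butyldimethylsilyloxy)-2,2,6-trimethyl-7-oxabicyclo[4.1.0]heptan-1-yl]ethan-1-ol | OCC[C@@]12O[C@]1(C)C[C@@H](O[Si](C)(C)C(C)(C)C)CC2(C)C
F3 | step 20 | (1S,4S,6R)-1-(2-hydroxyethyl)-2,2,6-trimethyl-7-oxabicyclo[4.1.0]heptan-4-ol | OCC[C@@]12O[C@]1(C)C[C@@H](O)CC2(C)C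
F4 | step 21 | (E)-5-[(1S,4S,6R)-4-hydroxy-2,2,6-trimethyl-7-oxabicyclo[4.1.0]heptan-1-yl]-3-methylpent-2-ene-1,4-diol (carbinol epimers) | OC/C=C(\C)C(O)C[C@@]12O[C@]1(C)C[C@@H](O)CC2(C)C
F5 | step 21 | (E)-4-hydroxy-5-[(1S,4S,6R)-4-hydroxy-2,2,6-trimethyl-7-oxabicyclo[4.1.0]heptan-1-yl]-3-methylpent-2-enal (carbinol epimers) | O=C/C=C(\C)C(O)C[C@@]12O[C@]1(C)C[C@@H](O)CC2(C)C
F6 | step 24 | (R)-4-[(3E,5E,7E,9E,11E)-12-iodo-3,7-dimethyltrideca-3,5,7,9,11-pentaen-1-yn-1-yl]-3,5,5-trimethylcyclohex-3-en-1-ol | CC1=C(C#C/C(C)=C/C=C/C(C)=C/C=C/C=C(C)/I)C(C)(C)C[C@H](O)C1
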